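The runs are simulated with constants of no real substance; scatter was added.

The flask holds 1.20 of reagent in the second phase for each starting material, yet the blue run, charged alike but for the protic impurity, shows just 7.8% of target after 50.0 min. That difference in impurity is worth 1.00% of the starting material, so we take blue as the early curve of this flask.

common to all: starting material 0.064 M
- red: reagent in the second phase 0.051 M; protic impurity 1.28 mM; run made earlier
- amber: reagent in the second phase 0.12 M; protic impurity 1.28 mM; run made earlier
- blue: reagent in the second phase 0.0768 M; protic impurity 0.64 mM; run made earlier
- flask: reagent in the second phase 0.0768 M; protic impurity 1.28 mM; time 1.5 h; volume of the second phase over the first 0.25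

| run | time / min | target / % | starting material / % |
|---|---|---|---|
| red | 3.00 | 0.1 | 98.1 |
| red | 8.00 | 0 | 97.6 |
| red | 15.0 | 0.3 | 96.4 |
| red | 25.0 | 1.9 | 96.7 |
| red | 30.0 | 2.3 | 95.6 |
| red | 40.0 | 3.3 | 94.1 |
| red | 50.0 | 5.4 | 92.6 |
| amber | 3.00 | 0 | 97.4 |
| amber | 8.00 | 0 | 97.6 |
| amber | 15.0 | 1.7 | 96.8 |
| amber | 25.0 | 3.7 | 94.3 |
| amber | 30.0 | 5.2 | 92.3 |
| amber | 40.0 | 7.9 | 89.0 |
| amber | 50.0 | 11.1 | 85.2 |
| blue | 5.00 | 0 | 98.7 |
| blue | 15.0 | 1.4 | 98.2 |
| blue | 25.0 | 2.7 | 96.2 |
| blue | 40.0 | 5.5 | 92.8 |
| blue | 50.0 | 7.8 | 90.6 |

(standard deviation of a reading: 0.3 percentage points)

- a species is counted by the starting material in it: one side product counts as two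
- in the second phase: reagent in the second phase; everything else is in the first
- charges count per volume of the first phase; a concentration in a rate is the amount of a species over the volume of its own phase; every rate counts per litre of the first phase
- what may be going on: starting material + target -> side product; reagent in the reaction phase <-> reagent in the second phase; starting material + reagent in the reaction phase -> target; starting material + protic impurity -> quenched substrate
- the earlier runs hold the two phases in the same ratio of volumes as the flask asked about

- alpha: doubling the amount of reagent in the second phase, all else as stated
- beta: doubling the transfer coefficient of the reagent in the second phase, all else as stated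

1. the target standing at 1.5 h, as a percentage of the starting material charged
2. the change that raises the amount of target at 1.5 h, in percent of the starting material charged most ("none" if none brings more than 2 percentage points) (alpha / beta / none)
3. amount of target at 1.5 h, in percent of the starting material charged, after beta

The blue run looks contradictory: its starting material falls, but target gains 1.4% in the first 15.0 min and then 5.1 percentage points between 25.0 min and 50.0 min, which is faster per minute. We read this as reagent that must first cross into the reaction phase, so the late readings form a line that starts late. We call the time at which that line, drawn through the readings at 25.0 min and 50.0 min, cuts the time axis the lag 11.8 min, an induction period. The same line read on the red run gives 11.4 min and on the amber run 12.5 min, though their charges of reagent differ by a factor of 2.35, while their target readings at 50.0 min differ by a factor of 2.06. So between these two runs the height of the readings moves with the charge, and the lag read from them stays close. Taking target in proportion to time past the lag, we reckon 16.0% for the flask at 1.5 h. The height moves with the charge in these runs and no run varies the transfer coefficient, so we commit to alpha.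

The forecast gives 14%, alpha and 19%: “Doubling the reagent charge roughly doubles the rate whatever limits it”.

The flask gives 16.9%. The best change is alpha, worth 14 points, and beta reaches 23.2%.

    starting material + target → side product (k = 3.40 L mol⁻¹ h⁻¹)
    reagent in the reaction phase ⇌ reagent in the second phase, rate k2*([reagent in the reaction phase] - [reagent in the second phase]/K2) per volume of the first phase (partition coefficient = 1.10, kL = 0.200 h⁻¹)
    starting material + reagent in the reaction phase → target (k = 6.20 L mol⁻¹ h⁻¹)
    starting material + protic impurity → quenched substrate (k = 1400 L mol⁻¹ h⁻¹)

The lag of 11.8 min gave 16.0% against 16.9%, and on the doubled charge, with that lag kept and the height doubled, it gives a gain of 16 points against the simulated 14 points. Part of why the flask stands this low is the pace of uptake of the reagent together with the time allowed. With that uptake made fast the same flask holds 31.4% of target, and left for 15.0 h it holds 48.9%.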